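I cannot read a product in proportion to its reagent out of Thursday's and Saturday's runs: with the same substrate and catalyst, raising the reagent from 22.0 mM to 34.0 mM lifts the product at 10.0 min from 8.48 mM to 11.0 mM, less than in proportion, but the substrates run down too and the readings scatter, so a plain use-up of the reagent stays open.

the same everywhere: free catalyst 2.5 mol%; racemization catalyst 5 mol%

| run | left-handed substrate | right-handed substrate | reagent | remark | time |
|---|---|---|---|---|---|
| Thursday's | 20 mM | 20 mM | 1.1 equiv | run made earlier |  |
| Saturday's | 20 mM | 20 mM | 1.7 equiv | run made earlier |  |
| Monday's | 30 mM | 30 mM | 2.2 equiv | run made earlier |  |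
| flask | 20 mM | 20 mM | 2.20 equiv |  | 15 min |

| run | time / min | left-handed product / % | right-handed product / % |
|---|---|---|---|
| Thursday's | 0.667 | 2.8 | 3.6 |
| Thursday's | 1.50 | 4.0 | 1.0 |
| Thursday's | 4.00 | 9.0 | 3.8 |
| Thursday's | 10.0 | 12.2 | 9.0 |
| Saturday's | 2.50 | 6.8 | 3.6 |
| Saturday's | 5.00 | 14.1 | 6.1 |
| Saturday's | 6.00 | 14.9 | 8.0 |
| Saturday's | 10.0 | 18.3 | 9.3 |
| Monday's | 0.667 | 6.3 | 4.0 |
| Monday's | 1.50 | 15.4 | 4.1 |
| Monday's | 4.00 | 22.9 | 10.7 |
| Monday's | 10.0 | 29.4 | 14.3 |

(each reading ± 1 percentage point)

- free catalyst is single-handed; left-handed substrate and right-handed substrate are mirror images of each other, charged as a racemate, each of them at the stated concentration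
- an excess is the difference of the two amounts in percent of their sum
- an excess is below zero if the other one leads

- left-handed product and right-handed product together, in percent of the left-handed substrate and right-handed substrate charged together, at 15 min
- excess of left-handed product over right-handed product in the product at 15 min
- whether the exchange between left-handed substrate and right-handed substrate keeps pace with the reaction: how far the product's excess at 15 min gets from its value without exchange to its value with instant exchange (above 80% keeps pace, below 20% hardly takes part, else lags behind)

I suppose that the reagent also wastes itself, the harder the more of it stands, and I read the product as a saturation curve on a double-reciprocal plot. The reciprocal of the product is then the reciprocal of a roof plus the reciprocal of reach times reagent charge. Reach is the share of the reagent that the substrates would take by themselves, a pseudo-first-order decay. Those two runs give a reach of 58.7% at 10.0 min and a roof of 24.7 mM, the product that a flask with these substrate and catalyst levels nears as its reagent charge grows.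

The flask has those levels and 44.0 mM of reagent. By 15 min its reach is 73.4%, so I reckon 14.0 mM of product, 35.0% of the substrates charged.

The weak link is the roof, which rests on two noisy readings, so I test it on Monday's run. If roof and reach rate both scale with catalyst times substrate, by 2.25, Monday's run should show 46.9% at 10.0 min, and it reads 43.7%. That is somewhat high, but I keep the roof. Pooling the readings at 10.0 min from Thursday's, Saturday's and Monday's runs gives an excess of about 29.5%, and I leave the exchange open.

The forecast says 33% (28% to 39%), an excess of 33% (26% to 40%) and, for the exchange, hardly takes part: “Exchange hardly contributes, though the data are noisy”.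

The flask gives 35.1% of product with an excess of 33.3%, and the exchange lags behind, getting 74% of the way to the excess with instant exchange.

    reagent → decomposition product (k = 5.76 × 10⁻⁴ min⁻¹)
    reagent + free catalyst + left-handed substrate → free catalyst + left-handed product (k = 5310 M⁻² min⁻¹)
    reagent + free catalyst + right-handed substrate → free catalyst + right-handed product (k = 2560 M⁻² min⁻¹)
    left-handed substrate + racemization catalyst ⇌ right-handed substrate + racemization catalyst, rate k4*[racemization catalyst]*[left-handed substrate] forward; the back reaction follows from the equilibrium constant (k = 291 M⁻¹ min⁻¹)
    2 reagent → homo dimer (k = 2.67 M⁻¹ min⁻¹)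

In the flask free catalyst stands at 100% at 15.0 min, with 13% of the reagent remaining. A neighbouring flask has 1.5 mol% of free catalyst, so its roof becomes 14.8 mM and its reach at 15 min becomes 54.9%, and the same reckoning gives 23.0%. That neighbour gives 24.7% with an excess of 33.9%, and its homo dimer reaches 13.7 mM, more than the 12.2 mM in the flask.

The data were generated by integration with constants of no real substance; noise was put on by code.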